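Take a one-step world first: first end groups meet dissolved second end groups, links appear, and a link stays a link. The runs refuse that world: in elm, links falls from 28% at 1.50 h to 6% at 5.00 h.

common to all: gas 62 mM (held)

|  | first end groups | remark | time |
|---|---|---|---|
| elm | 0.25 M (in portions, 2) | run made earlier; portions every 1.0 h |  |
| maple | 1 M (in portions, 2) | run made earlier; portions every 1.0 h |  |
| flask | 0.50 M (in portions, 2) | the portions of first end groups follow each other after 1.0 h, the first at the start | 8.0 h |

- elm (time / h: links / %, first end groups / %): 0.500: 22, 11; 1.50: 28, 28; 3.00: 17, 15; 5.00: 6, 3; 6.00: 1, 3
- maple (time / h: links / %, first end groups / %): 0.500: 18, 26; 1.50: 25, 53; 3.00: 8, 38; 5.00: 1, 27; 6.00: 5, 23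

(scatter of a reading: 2 percentage points)

- at the start none of second end groups is dissolved
- steps thought possible: second end groups + links -> over-reaction product; first end groups + second end groups <-> links + by-product; gas <-> second end groups

- amount of links in percent of the first end groups charged, at 1.5 h, 4.0 h and 8.0 h

Count everything as fractions of the charge. Once both portions are in, by-product is the fraction that has left first end groups. Take second end groups as held at saturation, a fraction g of the charge, 12.4% in this flask. If the reversible step stands near balance, links over first end groups, times by-product, over g, stays constant. You read this balance number as 2.90 in elm and 3.58 in maple at 1.50 h, mean 3.24. Links plus first end groups is a pool that shrinks as links goes on to over-reaction product. Between 1.50 h and 3.00 h, the loss from both runs over the links present gives 0.957 h⁻¹.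

Late on, by-product nears the whole charge, so links stands to first end groups as balance number times g. Links is then a fixed share of the pool, and this share times the loss rate is the tail rate, a pseudo-first-order fall. For this flask I reckon 0.274 h⁻¹.

Now take two ways to 8.0 h, both starting from 8.00% at 4.0 h, my mean of the two runs. Elm's own fall, 0.521 h⁻¹, gives 0.995%. The tail rate gives 2.67%. They part, and elm's fall is the one that cheats: with its smaller charge, elm has a tail rate of 0.426 h⁻¹, faster than this flask's. I commit to 26.5%, 8.00% and 2.67%.

The forecast says 27%, 7% and 1.2%, on the ground that “Links then decay by roughly 0.5–0.6 per hour”. At 8.0 h it stands below my figure.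

    second end groups + links → over-reaction product (k = 0.280 M⁻¹ min⁻¹)
    first end groups + second end groups ⇌ links + by-product (K = 2.70, k = 6.30 M⁻¹ min⁻¹)
    gas ⇌ second end groups, rate k3*(csat - [second end groups]) (kL = 14.0 min⁻¹)

The flask gives 23.8%, 8.38% and 2.40%, and the forecast counts as right within the tolerance set on the question. At 1.34 h links in this flask falls back to first end groups 38 times faster than it goes on, and at 8.0 h there are still 6.76% first end groups beside 2.40% links. From 4.0 h to 8.0 h links falls at 0.313 h⁻¹, against the tail rate of 0.274 h⁻¹. With half the charge, the tail rate 0.426 h⁻¹ carries elm's 6% at 5.00 h to 1.67%, and that flask holds 1.35% links.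

All runs are simulated on assumed constants; scatter was added.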